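**Plan**
The side chain is numbered C1' (OCH2) to C7', and the target is (2'R,3'R,5'R). The retrosynthesis cuts, in this order: C6'=C7' (cross-metathesis, back to a vinyl group), C5'–O (inversion), both epoxide C–O bonds (back to the (E)-C2'=C3' alkene through a cyclic iodocarbonate), O7–C1' (Mitsunobu ether), C1'–C2' and C3'–CH3 (carboalumination and hydroxymethylation of an alkyne), and C4'–C5' (propargylation of prop-2-enal).
Enabling feature: the epoxide carbon C3' stands 1,3 to O5' (O5'–C5'–C4'–C3'), so a carbonate on O5' can reach C3' through a six-membered 1,3-dioxan-2-one ring while C2' stays outside the ring and takes the iodine.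
Forward: daphnetin is converted into 7-hydroxy-8-methoxycoumarin, and prop-2-enal with 3-bromoprop-1-yne gives (S)-hex-1-en-5-yn-3-ol and then the (2E,5S)-diol. The chain is joined at O7, O5' becomes the tert-butyl carbonate, IBr closes the only new ring (the temporary dioxanone), and K2CO3/MeOH collapses it to the epoxide. C5' is then inverted and the vinyl group is extended to the 2-methylpropenyl end.
Stereochemistry: C5' comes from a Sharpless kinetic resolution (S). C3' is set by relay from C5' through the chair of the cyclisation (4,6-cis ring), and C2' by anti addition to the (E)-alkene followed by SN2 epoxide closure. Because the relay is 1,3-syn and the target is 1,3-anti, C5' is inverted afterwards (Mitsunobu) to (R).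

Key step: step 9

**Route**

Step 1
Reactants: 1 daphnetin (7,8-dihydroxy-2H-chromen-2-one)
Product: 2 8-hydroxy-7-[(4-methoxybenzyl)oxy]-2H-chromen-2-one
Conditions: 4-MeOC6H4CH2Cl (1.05 equiv), K2CO3 (1.0 equiv), DMF, 0 °C → rt
Reagents that add atoms: 4-methoxybenzyl chloride, COc1ccc(CCl)cc1
Why: Williamson etherification with one equivalent of base; the 7-hydroxyl is conjugated with the lactone carbonyl and is the more acidic phenol, so its phenoxide forms and is alkylated first, leaving the 8-hydroxyl free.

Step 2
Reactants: 2 8-hydroxy-7-[(4-methoxybenzyl)oxy]-2H-chromen-2-one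
Product: 3 8-methoxy-7-[(4-methoxybenzyl)oxy]-2H-chromen-2-one
Conditions: MeI, K2CO3, acetone, 50 °C
Reagents that add atoms: iodomethane, CI
Why: Williamson O-methylation of the remaining 8-phenol, under which the lactone and the benzylic ether are inert.

Step 3
Reactants: 3 8-methoxy-7-[(4-methoxybenzyl)oxy]-2H-chromen-2-one
Product: 4 7-hydroxy-8-methoxy-2H-chromen-2-one
Conditions: CF3CO2H, anisole, CH2Cl2, 0 °C → rt
Reagents that add atoms: none
Why: Acidolysis of the aryl 4-methoxybenzyl ether (SN1 loss of the stabilised benzylic cation, which anisole traps by Friedel–Crafts alkylation) frees the 7-phenol while the methyl ether and the coumarin stay intact.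

Step 4
Reactants: 5 prop-2-enal; 6 3-bromoprop-1-yne
Product: 8 rac-hex-1-en-5-yn-3-ol, via allenylzinc bromide 7 (not isolated)
Conditions: 6, zinc dust, THF, 0 °C; then 5, −78 → 0 °C; aq. NH4Cl
Reagents that add atoms: none
Why: Barbier-type propargylation in which the allenylzinc reagent adds 1,2 to the aldehyde by an SE2' pathway and so gives the homopropargylic alcohol; the carbinol centre is formed as the racemate.

Step 5
Reactants: 8 rac-hex-1-en-5-yn-3-ol
Product: 9 (3S)-hex-1-en-5-yn-3-ol
Conditions: Ti(OiPr)4 (0.2 equiv), D-(−)-diisopropyl tartrate (0.3 equiv), t-BuOOH (0.6 equiv), 4 Å MS, CH2Cl2, −20 °C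
Reagents that add atoms: none
Why: Sharpless kinetic resolution of a secondary allylic alcohol; with the (S,S)-tartrate ligand the (R)-enantiomer is epoxidised much faster (to its erythro epoxy alcohol), so running a little beyond half conversion should leave the (S)-alcohol, which becomes C5' of the chain.

Step 6
Reactants: 9 (3S)-hex-1-en-5-yn-3-ol
Product: 12 (2E,5S)-3-methylhepta-2,6-diene-1,5-diol, via alkenylalane alkoxide 10 (not isolated), via lithium alkenylalanate 11 (not isolated)
Conditions: Al(CH3)3 (3 equiv), Cp2ZrCl2 (0.25 equiv), CH2Cl2, 0 °C → rt; then n-BuLi, THF/hexane, −30 °C; (CH2O)n, rt; aq. potassium sodium tartrate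
Reagents that add atoms: trimethylaluminium, C[Al](C)C; formaldehyde (as paraformaldehyde), C=O
Why: Negishi carboalumination adds CH3 and Al syn across the terminal alkyne with Al at the terminal carbon (the hydroxyl is carried as its aluminium alkoxide), and hydroxymethylation of the derived alanate with formaldehyde proceeds with retention, which fixes the (E)-trisubstituted alkene; the vinyl group and C5 are untouched.

Step 7
Reactants: 12 (2E,5S)-3-methylhepta-2,6-diene-1,5-diol; 4 7-hydroxy-8-methoxy-2H-chromen-2-one
Product: 13 7-{[(2E,5S)-5-hydroxy-3-methylhepta-2,6-dien-1-yl]oxy}-8-methoxy-2H-chromen-2-one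
Conditions: PPh3, DIAD (1.05 equiv each), THF, 0 °C → rt
Reagents that add atoms: none
Why: Mitsunobu etherification in which the acidic 7-phenol displaces the oxyphosphonium ion of the unhindered primary allylic hydroxyl by SN2 far faster than anything happens at the secondary hydroxyl, so O7–C1' forms and C5' is not touched.

Step 8
Reactants: 13 7-{[(2E,5S)-5-hydroxy-3-methylhepta-2,6-dien-1-yl]oxy}-8-methoxy-2H-chromen-2-one
Product: 14 tert-butyl (3S,5E)-7-[(8-methoxy-2-oxo-2H-chromen-7-yl)oxy]-5-methylhepta-1,5-dien-3-yl carbonate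
Conditions: Boc2O, DMAP, MeCN, rt
Reagents that add atoms: di-tert-butyl dicarbonate, CC(C)(C)OC(=O)OC(=O)OC(C)(C)C
Why: DMAP-catalysed acylation of the secondary hydroxyl gives the mixed tert-butyl carbonate with retention at C5' and installs the internal oxygen nucleophile for the cyclisation.

Step 9
Reactants: 14 tert-butyl (3S,5E)-7-[(8-methoxy-2-oxo-2H-chromen-7-yl)oxy]-5-methylhepta-1,5-dien-3-yl carbonate
Product: 15 (4R,6S)-6-ethenyl-4-{(1S)-1-iodo-2-[(8-methoxy-2-oxo-2H-chromen-7-yl)oxy]ethyl}-4-methyl-1,3-dioxan-2-one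
Conditions: IBr (1.3 equiv, added in CH2Cl2), toluene, −85 °C; aq. Na2S2O3/NaHCO3
Reagents that add atoms: iodine monobromide, IBr
Why: IBr forms an iodonium ion on the electron-rich trisubstituted C2'=C3' alkene, the carbonate carbonyl oxygen opens it at the tertiary carbon C3' anti to iodine, and the resulting 2-tert-butoxy-1,3-dioxan-2-ylium ion loses its tert-butyl group to bromide. The closest known reaction is the iodocarbonate halocyclisation of homoallylic tert-butyl carbonates with IBr at low temperature, applied here to a trisubstituted alkene. The 1,3-dioxan-2-one ring closes in the 6-exo mode (O onto C3', with C2' left outside the ring carrying the iodine). C3' is controlled by C5' through a chair transition state in which the vinyl group and the iodonium-bearing C2' arm are equatorial and the methyl group axial, which gives the 4,6-cis ring and (3'R) from (5'S); C2' is controlled by the (E)-alkene geometry through stereospecific anti addition, which gives (2'S). The step needs site, regio- and facial selectivity: the trisubstituted alkene should outrun the monosubstituted vinyl group (further deactivated by the allylic carbonate) and the electron-poor coumarin, attack at C3' is favoured by its tertiary cation character and by the six- over the seven-membered ring, and the low temperature sharpens the equatorial preference in the chair.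

Step 10
Reactants: 15 (4R,6S)-6-ethenyl-4-{(1S)-1-iodo-2-[(8-methoxy-2-oxo-2H-chromen-7-yl)oxy]ethyl}-4-methyl-1,3-dioxan-2-one
Product: 17 7-{[(2R,3R)-3-[(2S)-2-hydroxybut-3-en-1-yl]-3-methyloxiran-2-yl]methoxy}-8-methoxy-2H-chromen-2-one, via iodo diol 16 (not isolated)
Conditions: K2CO3 (3 equiv), MeOH, 0 °C → rt; aq. NH4Cl
Reagents that add atoms: none
Why: Methanolysis of the cyclic carbonate frees the tertiary C3' alkoxide, which displaces the neighbouring iodide at C2' in a 3-exo-tet Williamson closure with inversion, so the epoxide keeps the geometry of the original (E)-alkene ((2'R,3'R)) and the C5' hydroxyl is released with retention.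

Step 11
Reactants: 17 7-{[(2R,3R)-3-[(2S)-2-hydroxybut-3-en-1-yl]-3-methyloxiran-2-yl]methoxy}-8-methoxy-2H-chromen-2-one
Product: 18 (2R)-1-[(2R,3R)-3-{[(8-methoxy-2-oxo-2H-chromen-7-yl)oxy]methyl}-2-methyloxiran-2-yl]but-3-en-2-yl 4-nitrobenzoate
Conditions: 4-O2NC6H4CO2H, PPh3, DIAD, THF, 0 °C → rt
Reagents that add atoms: 4-nitrobenzoic acid, OC(=O)c1ccc(cc1)[N+](=O)[O-]
Why: Mitsunobu esterification in which 4-nitrobenzoate displaces the C5' oxyphosphonium ion by SN2 with inversion, converting (5'S) into the (5'R) configuration of the target; the near-neutral conditions should leave the epoxide closed.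

Step 12
Reactants: 18 (2R)-1-[(2R,3R)-3-{[(8-methoxy-2-oxo-2H-chromen-7-yl)oxy]methyl}-2-methyloxiran-2-yl]but-3-en-2-yl 4-nitrobenzoate
Product: 19 7-{[(2R,3R)-3-[(2R)-2-hydroxybut-3-en-1-yl]-3-methyloxiran-2-yl]methoxy}-8-methoxy-2H-chromen-2-one
Conditions: K2CO3 (0.3 equiv), MeOH, 0 °C
Reagents that add atoms: none
Why: Base-catalysed transesterification with methanol cleaves the activated aryl ester at the acyl carbon, so the C5'–O bond and its (R) configuration are kept, and the coumarin and epoxide should tolerate these mild conditions.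

Step 13
Reactants: 19 7-{[(2R,3R)-3-[(2R)-2-hydroxybut-3-en-1-yl]-3-methyloxiran-2-yl]methoxy}-8-methoxy-2H-chromen-2-one
Product: 20 7-{[(2R,3R)-3-[(2R)-2-hydroxy-4-methylpent-3-en-1-yl]-3-methyloxiran-2-yl]methoxy}-8-methoxy-2H-chromen-2-one (target)
Conditions: 2-methylbut-2-ene (large excess), second-generation Grubbs catalyst RuCl2(=CHPh)(H2IMes)(PCy3) (5 mol %), CH2Cl2, 40 °C, sealed tube
Reagents that add atoms: 2-methylbut-2-ene, CC=C(C)C
Why: Olefin cross-metathesis exchanges the terminal CH2 of the vinyl group for the isopropylidene unit of 2-methylbut-2-ene (propene is lost); the free allylic hydroxyl is tolerated, the electron-poor coumarin C3=C4 bond does not take part, and no stereocentre is affected.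

**Compound list**
1 | daphnetin (7,8-dihydroxy-2H-chromen-2-one) | Oc1ccc2ccc(=O)oc2c1O | starting material
2 | 8-hydroxy-7-[(4-methoxybenzyl)oxy]-2H-chromen-2-one | COc1ccc(COc2ccc3ccc(=O)oc3c2O)cc1 | intermediate
3 | 8-methoxy-7-[(4-methoxybenzyl)oxy]-2H-chromen-2-one | COc1ccc(COc2ccc3ccc(=O)oc3c2OC)cc1 | intermediate
4 | 7-hydroxy-8-methoxy-2H-chromen-2-one | COc1c(O)ccc2ccc(=O)oc12 | intermediate
5 | prop-2-enal | C=CC=O | starting material
6 | 3-bromoprop-1-yne | C#CCBr | starting material
7 | allenylzinc bromide (bromo(propa-1,2-dien-1-yl)zinc) | C=C=C[Zn]Br | intermediate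
8 | rac-hex-1-en-5-yn-3-ol | C#CCC(O)C=C | intermediate
9 | (3S)-hex-1-en-5-yn-3-ol | C#CC[C@H](O)C=C | intermediate
10 | alkenylalane alkoxide: [(1E,4S)-4-[(dimethylalumanyl)oxy]-2-methylhexa-1,5-dien-1-yl]dimethylalumane | C[Al](C)/C=C(\C)C[C@H](O[Al](C)C)C=C | intermediate
11 | lithium alkenylalanate: lithium butyl[(1E,4S)-4-[(dimethylalumanyl)oxy]-2-methylhexa-1,5-dien-1-yl]dimethylaluminate | [Li+].CCCC[Al-](C)(C)/C=C(\C)C[C@H](O[Al](C)C)C=C | intermediate
12 | (2E,5S)-3-methylhepta-2,6-diene-1,5-diol | OC/C=C(\C)C[C@H](O)C=C | intermediate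
13 | 7-{[(2E,5S)-5-hydroxy-3-methylhepta-2,6-dien-1-yl]oxy}-8-methoxy-2H-chromen-2-one | COc1c(OC/C=C(\C)C[C@H](O)C=C)ccc2ccc(=O)oc12 | intermediate
14 | tert-butyl (3S,5E)-7-[(8-methoxy-2-oxo-2H-chromen-7-yl)oxy]-5-methylhepta-1,5-dien-3-yl carbonate | COc1c(OC/C=C(\C)C[C@H](OC(=O)OC(C)(C)C)C=C)ccc2ccc(=O)oc12 | intermediate
15 | (4R,6S)-6-ethenyl-4-{(1S)-1-iodo-2-[(8-methoxy-2-oxo-2H-chromen-7-yl)oxy]ethyl}-4-methyl-1,3-dioxan-2-one | COc1c(OC[C@H](I)[C@@]2(C)C[C@@H](C=C)OC(=O)O2)ccc2ccc(=O)oc12 | intermediate
16 | iodo diol: 7-{[(2S,3R,5S)-3,5-dihydroxy-2-iodo-3-methylhept-6-en-1-yl]oxy}-8-methoxy-2H-chromen-2-one | COc1c(OC[C@H](I)[C@](C)(O)C[C@H](O)C=C)ccc2ccc(=O)oc12 | intermediate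
17 | 7-{[(2R,3R)-3-[(2S)-2-hydroxybut-3-en-1-yl]-3-methyloxiran-2-yl]methoxy}-8-methoxy-2H-chromen-2-one | COc1c(OC[C@H]2O[C@]2(C)C[C@H](O)C=C)ccc2ccc(=O)oc12 | intermediate
18 | (2R)-1-[(2R,3R)-3-{[(8-methoxy-2-oxo-2H-chromen-7-yl)oxy]methyl}-2-methyloxiran-2-yl]but-3-en-2-yl 4-nitrobenzoate | COc1c(OC[C@H]2O[C@]2(C)C[C@@H](OC(=O)c3ccc(cc3)[N+](=O)[O-])C=C)ccc2ccc(=O)oc12 | intermediate
19 | 7-{[(2R,3R)-3-[(2R)-2-hydroxybut-3-en-1-yl]-3-methyloxiran-2-yl]methoxy}-8-methoxy-2H-chromen-2-one | COc1c(OC[C@H]2O[C@]2(C)C[C@@H](O)C=C)ccc2ccc(=O)oc12 | intermediate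
20 | 7-{[(2R,3R)-3-[(2R)-2-hydroxy-4-methylpent-3-en-1-yl]-3-methyloxiran-2-yl]methoxy}-8-methoxy-2H-chromen-2-one | COc1c(OC[C@H]2O[C@]2(C)C[C@@H](O)C=C(C)C)ccc2ccc(=O)oc12 | target

**Totals**
Total step count: 13.
Longest linear sequence: 10 steps (steps 4 to 13, from prop-2-enal and 3-bromoprop-1-yne); the three-step branch to 4 joins at step 7.

**Steps most likely to fail**

Step 9 (key cyclisation). The facial selectivity may be poor if the chair with the C2' arm equatorial and the methyl group axial is not preferred strongly enough, so that the C3' epimeric ring forms alongside. IBr may also be consumed by iodination of the electron-rich aromatic ring. The fallback replaces the substrate-relayed oxygen delivery by a reagent-controlled epoxidation. Setting out from 13, Shi epoxidation with the D-fructose-derived ketone (KHSO5 as its triple salt 2KHSO5·KHSO4·K2SO4, K2CO3 buffer, MeCN/dimethoxymethane/water, 0 °C) should epoxidise the trisubstituted C2'=C3' alkene. By analogy with the (R,R) epoxides this ketone gives from trans-disubstituted and trisubstituted alkenes, attack should come from the face that leads to (2'R,3'R); the vinyl group and the coumarin are poor substrates for the dioxirane. This leads directly to 17, where the route is rejoined at step 11; no new compound arises on this way (F0).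

Step 6. With the hydroxyl carried as its aluminium alkoxide, transfer of the alkenyl group from the alanate to formaldehyde may be slow, so that protonolysis to the 1,1-disubstituted alkene competes; the unprotected diol also offers two hydroxyls to the etherification of step 7. The fallback masks the hydroxyl. Setting out from 9, silylation (t-BuMe2SiCl, imidazole, DMF) gives tert-butyl{[(3S)-hex-1-en-5-yn-3-yl]oxy}dimethylsilane F1. Carboalumination and hydroxymethylation as in step 6, now without an alkoxide, give (2E,5S)-5-{[tert-butyl(dimethyl)silyl]oxy}-3-methylhepta-2,6-dien-1-ol F2. Mitsunobu etherification with 4 gives 7-{[(2E,5S)-5-{[tert-butyl(dimethyl)silyl]oxy}-3-methylhepta-2,6-dien-1-yl]oxy}-8-methoxy-2H-chromen-2-one F3, and Bu4NF in THF then releases 13, where the route is rejoined at step 8.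

Step 11. The allylic oxyphosphonium ion may react by SN2' attack at the vinyl terminus, by elimination to a diene, or with partial loss of stereochemical integrity instead of clean SN2 inversion. The fallback corrects C5' by oxidation and reagent-controlled reduction rather than by substitution. Setting out from 17, cross-metathesis with 2-methylbut-2-ene under the conditions of step 13 gives the (5'S) epimer of the target, 7-{[(2R,3R)-3-[(2S)-2-hydroxy-4-methylpent-3-en-1-yl]-3-methyloxiran-2-yl]methoxy}-8-methoxy-2H-chromen-2-one F4. MnO2 in CH2Cl2 oxidises the allylic alcohol to the enone 8-methoxy-7-{[(2R,3R)-3-methyl-3-(4-methyl-2-oxopent-3-en-1-yl)oxiran-2-yl]methoxy}-2H-chromen-2-one F5. Corey–Bakshi–Shibata reduction with the (S)-methyl oxazaborolidine and catecholborane at −78 °C, the alkenyl group acting as the large substituent, should then deliver the (5'R) alcohol, which is 20, the end of the route.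

Further compounds
F0 | step 9 | none | none
F1 | step 6 | tert-butyl{[(3S)-hex-1-en-5-yn-3-yl]oxy}dimethylsilane | C#CC[C@H](O[Si](C)(C)C(C)(C)C)C=C
F2 | step 6 | (2E,5S)-5-{[tert-butyl(dimethyl)silyl]oxy}-3-methylhepta-2,6-dien-1-ol | OC/C=C(\C)C[C@H](O[Si](C)(C)C(C)(C)C)C=C
F3 | step 6 | 7-{[(2E,5S)-5-{[tert-butyl(dimethyl)silyl]oxy}-3-methylhepta-2,6-dien-1-yl]oxy}-8-methoxy-2H-chromen-2-one | COc1c(OC/C=C(\C)C[C@H](O[Si](C)(C)C(C)(C)C)C=C)ccc2ccc(=O)oc12
F4 | step 11 | 7-{[(2R,3R)-3-[(2S)-2-hydroxy-4-methylpent-3-en-1-yl]-3-methyloxiran-2-yl]methoxy}-8-methoxy-2H-chromen-2-one | COc1c(OC[C@H]2O[C@]2(C)C[C@H](O)C=C(C)C)ccc2ccc(=O)oc12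
F5 | step 11 | 8-methoxy-7-{[(2R,3R)-3-methyl-3-(4-methyl-2-oxopent-3-en-1-yl)oxiran-2-yl]methoxy}-2H-chromen-2-one | COc1c(OC[C@H]2O[C@]2(C)CC(=O)C=C(C)C)ccc2ccc(=O)oc12
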